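All runs were generated by integration with made-up constants; noise was put on by code.

The pitfall with a target curve that bends over is to read its height as what was made, when height is what was made minus what was spent.

| flask | substrate | coupling partner | time |
|---|---|---|---|
| larch | 150 mM | 150 mM |  |
| cedar | 60.0 mM | 60.0 mM |  |
| oak | 150 mM | 450 mM |  |
| maple | 50.0 mM | 150 mM | 56 min |

- larch run (time / min: [target] / mM): 2.5: 6.2; 7.5: 27.1; 14: 46.6; 23: 60.0; 33: 66.1; 44: 70.2; 56: 72.3
- cedar run (time / min: [target] / mM): 2.5: 1.1; 7.5: 8.1; 14: 16.5; 23: 24.8; 33: 29.6; 44: 33.2; 56: 34.6
- oak run (time / min: [target] / mM): 2.5: 10.2; 7.5: 30.5; 14: 45.1; 23: 48.7; 33: 45.0; 44: 39.0; 56: 32.5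

(scatter of a reading: 0.8 mM)

- the power of [substrate] that the first rate follows, about the charge of the larch run; measure it at two percent of substrate made into target (one fixed amount of target, the same in the runs compared)
- the power of [coupling partner] that the first rate follows, about the charge of the larch run; measure it at two percent of substrate made into target
- target in the maple run at 56 min, as a share of the substrate charged

- Overall: substrate + coupling partner -> target.
- Constant volume, constant temperature.
- The analysis sees a species whether free or bound.
- An order is taken over about fifteen percent of the charge, up and down.

The oak run shows the spending: target stands at 32.5% of the substrate charge at 23 min, then sinks to 21.7% at 56 min. Coupling partner is charged above substrate in the oak run, so as an untested working assumption I treat the loss as pseudo-first-order, with strength proportional to the partner charge; the reckonings below rest on that assumption. I carry one quantity, the loss count, the number of e-foldings target suffers in 56 min under maple's partner charge.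

I reach it by two ways. Oak's tail, from 33 min to 56 min, decays at 0.0141 /min; maple's partner charge is a third of oak's, so this gives 0.264. Separately, the larch run ends at 48.2% of its charge and the cedar run at 57.7%. If both make the same share, the logarithm of that ratio is the count belonging to their difference in partner charge, and scaling it gives 0.299. Different flasks give nearly the same number, so I carry the mean, 0.281.

Maple has oak's ratio of partner to substrate, so I take oak's final share and undo the difference between their counts. My reckoning for maple is 38.0%. I make no reckoning of the orders.

The forecast gives 0.65 and 0.35 for the orders and 44% for maple, above mine, holding that “Oak's decline shows target is consumed by partner”.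

The flask gives 0.65, 0.29 and 41.9%.

    substrate ⇌ intermediate + by-product (0.04734 /min, 1.896 /M/min)
    intermediate + coupling partner → target (5.016 /M/min)
    target + coupling partner → side product (0.3234 /M/min)
    2 coupling partner ⇌ idle reagent dimer, settled at all times (3.920 /M)

The shortfall in maple comes chiefly from target + coupling partner → side product. The simulated maple run without that step ends at 88.3% instead of 41.9%; the logarithm of that ratio of final shares is 0.745, larger than my 0.281, and both figures are net of target made late. That step costs maple 46 percentage points, which is 80% of what is missing.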